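At 12.0 h the larch run read 41 % target, which makes 2770 molecules of target for each enzyme charged, although the added ligand had been charged at 3.02 times the enzyme.

- larch: substrate 29 mM; enzyme 4.3 µM; added ligand 13 µM; run made earlier
- flask: substrate 29 mM; enzyme 2.9 µM; added ligand 13 µM

larch run (percent of the substrate charged)

| time / h | target / % |
|---|---|
| 1.00 | 6 |
| 2.00 | 10 |
| 3.00 | 8 |
| 6.00 | 19 |
| 12.0 | 41 |

(each reading ± 1.5 percentage points)

- apparent order in enzyme when 20 % of the substrate are converted (percent change of the rate of making target for one percent more enzyme charged)
- factor on the rate of making target when 20 % of the substrate are converted if enzyme is charged twice over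

- no earlier run changes the charge of enzyme; that part of a forecast is a guess

Those two numbers seemed to me at odds if the ligand holds enzyme, but they go together if it holds enzyme reversibly and a free remainder does the work, and then the order in enzyme can differ from the plain case. I took the case without binding as the zero of my scale, with order 1 and doubling factor 2. For the other end, strong binding with ligand in excess, I reckoned the charge of ligand less the charge of enzyme, 10.1 µM, the spare ligand. Free enzyme then goes as enzyme charged over spare ligand, so the order is the ligand charge over the spare ligand, 1.29, and charging enzyme twice over gives 2.81. I expected this flask between the two ends.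

The forecast stood at my zero, with an order of 1 (range 0.75 to 1.45) and a factor of 2 (range 1.6 to 2.8), on the ground that “The default for a simple catalyst is first order”.

The flask gave an order of 1.2 and a factor of 2.61.

    enzyme + added ligand ⇌ idle complex, settled at all times (K = 1.35 × 10⁶ L mol⁻¹)
    substrate + enzyme → target + enzyme, rate k2*[substrate]^2.5*[enzyme]/(1 + ([substrate]/Kh2)^2.5) (12.7 mM, k = 54500 L²·⁵ mol⁻²·⁵ s⁻¹)

Taking the binding away in a simulated run of this flask lowers the order from 1.2 to 1.0, and in the flask itself free ligand stood at 10.3 µM, close to the spare ligand of 10.1 µM, with 6.71 % of the enzyme free. In the larch run the spare ligand is 8.70 µM, so my reckoning puts its free enzyme at 1.72 times that of the flask. If early target goes in step with free enzyme, that estimate scales the flask's 12.5 % target after 6 h to 21.5 %, where the larch run read 19 % at 6.00 h.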